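**Plan**
- Cuts, in retrosynthetic order: C7=CH2 (from a C7 ketone); C3–Br and C2–Cl (from a C2=C3 alkene through its epoxide); C6–C1 and C5–C4 of ring B (Diels–Alder of isoprene on a ring A exocyclic enone); C10–Br (from C10–OH with inversion); C10–C11 of ring A (carbonyl-ene closure of an acyclic aldehyde).
- Forward: 5,6-dimethylhept-5-enal → ring A by C10–C11 closure → C7 oxidation and C10 bromination → ring B by cycloaddition at C6=C5 → trans-diaxial Cl/Br on ring B → C7 methylenation.
- Enabling feature: in ring A the halogen-bearing C10 lies next to the gem-dimethyl C11, whose other neighbour is the fully substituted C6. With C6 carried as an alkene carbon, O–C10–C11–C6=C5 is a homoallylic alcohol (the ene retron), so an aldehyde carbon (C10) and a tetrasubstituted alkene (C6=C11, methyl C5 on C6) suffice. The C6=C5 bond left by the ene step is the dienophile for ring B.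
- Stereochemistry: C10 from the BINOLate–Ti(ClO4)2 catalyst in the ene step, then inverted on bromination; C6 from C10 (diene adds anti to Br); C2 and C3 from C6, which locks ring B (C11 equatorial, C7 axial): epoxidation anti to C7, diaxial chloride opening, bromide with retention.

Key step: step 4

Remark: atom numbers are chamigrene numbers (ring B C1–C5, spiro C6, ring A C7–C11; C10 bears Br, C11 the two methyls, C7 the methylene).
Remark: the enantiomer of the BINOL-derived titanium catalyst is chosen to give the (R)-alcohol 7.

**Route**

Step 1
Reactants: 1 2,3-dimethylbuta-1,3-diene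
Product: 2 1-bromo-2,3-dimethylbut-2-ene
Conditions: HBr (33% in AcOH, 1.0 equiv), 0 °C
Reagents that add atoms: hydrogen bromide, Br
Why: Electrophilic 1,4-hydrobromination through the tertiary allyl cation should give the more stable primary allylic bromide with the tetrasubstituted alkene; no stereocenter is formed.

Step 2
Reactants: 2 1-bromo-2,3-dimethylbut-2-ene; 3 2-(2-bromoethyl)-1,3-dioxolane
Product: 5 2-(4,5-dimethylhex-4-en-1-yl)-1,3-dioxolane, via dioxolanylethylmagnesium bromide 4 (not isolated)
Conditions: 3, Mg, THF, 25 °C; then 2, Li2CuCl4 (3 mol %), THF, −10 to 0 °C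
Reagents that add atoms: none
Why: Copper-catalysed Grignard cross-coupling with an allylic bromide, in which SN2 attack at the primary carbon is favoured because the other allyl terminus is fully substituted; no stereocenter is formed.

Step 3
Reactants: 5 2-(4,5-dimethylhex-4-en-1-yl)-1,3-dioxolane
Product: 6 5,6-dimethylhept-5-enal
Conditions: AcOH/H2O/THF (3:1:1), 45 °C
Reagents that add atoms: water, O
Why: Acid-catalysed acetal hydrolysis under conditions too weak to protonate the tetrasubstituted alkene; no stereocenter is formed.

Step 4
Reactants: 6 5,6-dimethylhept-5-enal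
Product: 7 (R)-2,2-dimethyl-3-methylenecyclohexan-1-ol
Conditions: BINOL (20 mol %, enantiomer giving the (R)-alcohol), TiCl2(OiPr)2 (20 mol %), AgClO4 (40 mol %), 4 Å MS, CH2Cl2, −30 °C
Reagents that add atoms: none
Why: Proposed new method: the BINOLate–Ti(ClO4)2 Lewis acid binds the aldehyde, C10 is attacked by C11 of the electron-rich tetrasubstituted alkene and the oxygen takes a hydrogen from the C5 methyl on C6 through a six-membered array, so that C10–C11 forms and the double bond moves to C6=C5 (intramolecular carbonyl-ene reaction). The closest known reaction types are the Me2AlCl-promoted carbonyl-ene cyclization of aldehydes tethered to the central carbon of the ene unit, the intermolecular ene reaction of aldehydes with 2,3-dimethylbut-2-ene, which also forms a quaternary carbon, and BINOL–titanium-catalysed enantioselective ene cyclizations; new is their combination on an unactivated aldehyde with a tetrasubstituted alkene. Ring A closes in a 6-endo mode at the alkene (exo at the carbonyl) through a chair. The only new stereocenter, C10, is set by the chiral ligand on titanium, which shields one face of the bound aldehyde. The step needs six-ring over five-ring closure and an exocyclic over an endocyclic alkene: C6 and C11 are both fully substituted, so charge build-up is equal at either carbon and the strain-free chair to the six-ring should win, and only the freely rotating C5 methyl, not the ring C7–H, should reach the metal-bound oxygen.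

Step 5
Reactants: 7 (R)-2,2-dimethyl-3-methylenecyclohexan-1-ol
Product: 8 (1R)-2,2-dimethyl-3-methylenecyclohexane-1,4-diol (both epimers at the new carbinol carbon C7)
Conditions: SeO2 (0.3 equiv), tBuOOH (2 equiv), CH2Cl2, 25 °C
Reagents that add atoms: tert-butyl hydroperoxide, CC(C)(C)OO
Why: Allylic hydroxylation with SeO2 (ene reaction, then 2,3-sigmatropic shift) should oxidize C7, the only allylic CH2, and return the double bond to C6=C5; the new C7 carbinol center is uncontrolled and is removed in step 6.

Step 6
Reactants: 8 (1R)-2,2-dimethyl-3-methylenecyclohexane-1,4-diol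
Product: 9 (R)-4-hydroxy-3,3-dimethyl-2-methylenecyclohexan-1-one
Conditions: MnO2 (activated, excess), CH2Cl2, 25 °C
Reagents that add atoms: none
Why: Allylic alcohol oxidation with MnO2 should touch only the allylic C7 alcohol, so the saturated C10 alcohol and its configuration are kept.

Step 7
Reactants: 9 (R)-4-hydroxy-3,3-dimethyl-2-methylenecyclohexan-1-one
Product: 10 (S)-4-bromo-3,3-dimethyl-2-methylenecyclohexan-1-one
Conditions: CBr4 (1.5 equiv), PPh3 (1.5 equiv), CH2Cl2, 0 to 40 °C
Reagents that add atoms: carbon tetrabromide, BrC(Br)(Br)Br
Why: Appel reaction, in which bromide displaces the oxyphosphonium group at C10 by SN2 with inversion (R to S), as known for neopentyl cyclohexanols whose leaving group can sit axial, while the electron-poor enone next to C11 disfavours ionization, methyl shift and alkene participation.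

Step 8
Reactants: 10 (S)-4-bromo-3,3-dimethyl-2-methylenecyclohexan-1-one; 11 isoprene (2-methylbuta-1,3-diene)
Product: 12 (6R,10S)-10-bromo-3,11,11-trimethylspiro[5.5]undec-2-en-7-one
Conditions: isoprene (5 equiv), Me2AlCl (20 mol %), CH2Cl2, −78 to −20 °C
Reagents that add atoms: none
Why: Lewis-acid-catalysed Diels–Alder reaction, in which the more nucleophilic diene terminus bonds to the exocyclic CH2 (C5) and so puts the methyl on C3, and the diene should add to the face of C6 anti to the C10 bromine (bromine-equatorial half-chair, the other face being blocked by the axial C11 methyl), which sets the spiro center C6.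

Step 9
Reactants: 12 (6R,10S)-10-bromo-3,11,11-trimethylspiro[5.5]undec-2-en-7-one
Product: 13 (2S,3R,6R,10S)-10-bromo-2,3-epoxy-3,11,11-trimethylspiro[5.5]undecan-7-one
Conditions: mCPBA (1.1 equiv), CH2Cl2, 0 °C
Reagents that add atoms: 3-chloroperbenzoic acid, OOC(=O)c1cccc(Cl)c1
Why: Prilezhaev epoxidation; ring B carries the bulky C11 equatorial and the C7 carbonyl axial, so the peracid should add to the C2=C3 face anti to C7, which sets C2 and C3.

Step 10
Reactants: 13 (2S,3R,6R,10S)-10-bromo-2,3-epoxy-3,11,11-trimethylspiro[5.5]undecan-7-one
Product: 14 (2R,3R,6R,10S)-10-bromo-2-chloro-3-hydroxy-3,11,11-trimethylspiro[5.5]undecan-7-one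
Conditions: LiCl (3 equiv), AcOH (3 equiv), THF, 25 °C
Reagents that add atoms: lithium chloride, [Li+].[Cl-]
Why: Epoxide opening by chloride under the Fürst–Plattner rule, in which SN2 attack at the secondary C2 with inversion should give the trans-diaxial chlorohydrin (axial C2–Cl, axial C3–OH).

Step 11
Reactants: 14 (2R,3R,6R,10S)-10-bromo-2-chloro-3-hydroxy-3,11,11-trimethylspiro[5.5]undecan-7-one
Product: 15 (2R,3R,6R,10S)-3,10-dibromo-2-chloro-3,11,11-trimethylspiro[5.5]undecan-7-one
Conditions: HBr (gas, excess), CH2Cl2, −20 to 0 °C
Reagents that add atoms: hydrogen bromide, Br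
Why: SN1 substitution with neighbouring-group participation, in which the antiperiplanar axial chlorine bridges C3 as water leaves and bromide opens the chloronium ion at the tertiary C3, so that C3 should keep its configuration with bromine axial and trans to chlorine.

Step 12
Reactants: 15 (2R,3R,6R,10S)-3,10-dibromo-2-chloro-3,11,11-trimethylspiro[5.5]undecan-7-one
Product: 16 (2R,3R,6S,10S)-3,10-dibromo-2-chloro-3,11,11-trimethyl-7-methylenespiro[5.5]undecane
Conditions: Cp2TiMe2 (3 equiv), toluene, 65 °C, dark
Reagents that add atoms: dimethyltitanocene, [CH3-].[CH3-].[Ti+4].c1cc[cH-]c1.c1cc[cH-]c1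
Why: Petasis methylenation, in which the titanium methylidene formed on heating adds to the hindered C7 ketone under non-basic conditions, so the alkyl halides and the four stereocenters should stay untouched.

**Compound list**
1 | 2,3-dimethylbuta-1,3-diene | C=C(C)C(C)=C | starting material
2 | 1-bromo-2,3-dimethylbut-2-ene | CC(C)=C(C)CBr | intermediate
3 | 2-(2-bromoethyl)-1,3-dioxolane | BrCCC1OCCO1 | starting material
4 | [2-(1,3-dioxolan-2-yl)ethyl]magnesium bromide (dioxolanylethylmagnesium bromide) | Br[Mg]CCC1OCCO1 | intermediate
5 | 2-(4,5-dimethylhex-4-en-1-yl)-1,3-dioxolane | CC(C)=C(C)CCCC1OCCO1 | intermediate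
6 | 5,6-dimethylhept-5-enal | CC(C)=C(C)CCCC=O | intermediate
7 | (R)-2,2-dimethyl-3-methylenecyclohexan-1-ol | C=C1CCC[C@@H](O)C1(C)C | intermediate
8 | (1R)-2,2-dimethyl-3-methylenecyclohexane-1,4-diol, both C4 epimers | OC1CC[C@@H](O)C(C)(C)C1=C | intermediate
9 | (R)-4-hydroxy-3,3-dimethyl-2-methylenecyclohexan-1-one | O=C1CC[C@@H](O)C(C)(C)C1=C | intermediate
10 | (S)-4-bromo-3,3-dimethyl-2-methylenecyclohexan-1-one | O=C1CC[C@H](Br)C(C)(C)C1=C | intermediate
11 | isoprene (2-methylbuta-1,3-diene) | C=CC(C)=C | starting material
12 | (6R,10S)-10-bromo-3,11,11-trimethylspiro[5.5]undec-2-en-7-one | O=C1CC[C@H](Br)C(C)(C)[C@]12CCC(C)=CC2 | intermediate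
13 | (2S,3R,6R,10S)-10-bromo-2,3-epoxy-3,11,11-trimethylspiro[5.5]undecan-7-one | O=C1CC[C@H](Br)C(C)(C)[C@]12CC[C@@]3(C)O[C@H]3C2 | intermediate
14 | (2R,3R,6R,10S)-10-bromo-2-chloro-3-hydroxy-3,11,11-trimethylspiro[5.5]undecan-7-one | O=C1CC[C@H](Br)C(C)(C)[C@]12CC[C@@](C)(O)[C@H](Cl)C2 | intermediate
15 | (2R,3R,6R,10S)-3,10-dibromo-2-chloro-3,11,11-trimethylspiro[5.5]undecan-7-one | O=C1CC[C@H](Br)C(C)(C)[C@]12CC[C@@](C)(Br)[C@H](Cl)C2 | intermediate
16 | (2R,3R,6S,10S)-3,10-dibromo-2-chloro-3,11,11-trimethyl-7-methylenespiro[5.5]undecane | C=C1CC[C@H](Br)C(C)(C)[C@]12CC[C@@](C)(Br)[C@H](Cl)C2 | target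

Total step count: 12. Longest linear sequence: 12 steps (from 1).

**Steps most likely to fail**

Step 4 (Proposed new method). The ring may close at the nearer alkene carbon to give a five-membered ring, the proton may be lost into the ring instead of from the C5 methyl, or the BINOLate–Ti(ClO4)2 catalyst may discriminate the faces of the unactivated aldehyde poorly. Fallback, from 6 back to 7: the closure is run without chiral control with Me2AlCl in CH2Cl2 at −78 °C, a known Lewis-acid carbonyl-ene cyclization, to give racemic 2,2-dimethyl-3-methylenecyclohexan-1-ol F1. Swern oxidation then gives 2,2-dimethyl-3-methylenecyclohexan-1-one F2. Corey–Bakshi–Shibata reduction of F2 ((S)-2-methyl-CBS-oxazaborolidine, BH3·SMe2), whose carbonyl lies between a quaternary carbon and a CH2 group, should return to 7.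

Step 7. SN2 attack at the neopentyl C10 may be slow, so that elimination toward C9 or addition of the phosphine to the enone competes. Fallback, from 9 back to 10: activation and substitution are separated. Triflic anhydride and 2,6-lutidine in CH2Cl2 at −78 °C give (R)-2,2-dimethyl-3-methylene-4-oxocyclohexyl trifluoromethanesulfonate F3, which tetrabutylammonium bromide in toluene should displace by SN2 with inversion, without any phosphine present.

Step 11. The tertiary alcohol may ionize without chlorine bridging, which would lead to elimination or to bromide attack from the wrong face. Fallback, from 12 directly to 15, bypassing 13 and 14: anti addition of bromine chloride from tetrabutylammonium dichlorobromate in CH2Cl2 at −78 to 0 °C. The bromonium ion should form on the C2=C3 face anti to the axial C7, and chloride should open it trans-diaxially at C2 (Fürst–Plattner rule), which places bromine on C3 and chlorine on C2. This path makes no compound outside the list (F0).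

**Further compounds**
F1 | step 4 | racemic 2,2-dimethyl-3-methylenecyclohexan-1-ol | C=C1CCCC(O)C1(C)C
F2 | step 4 | 2,2-dimethyl-3-methylenecyclohexan-1-one | C=C1CCCC(=O)C1(C)C
F3 | step 7 | (R)-2,2-dimethyl-3-methylene-4-oxocyclohexyl trifluoromethanesulfonate | O=C1CC[C@@H](OS(=O)(=O)C(F)(F)F)C(C)(C)C1=C
F0 | step 11 | none | none
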